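**Retrosynthetic overview**

1. The end game is a double esterification of the two free 3-hydroxyls with tri-O-benzylgallic acid, then global hydrogenolysis.
2. The upper bond C4(upper)–C8(middle) comes from a C8 aryllithium of the middle unit adding to an upper-unit 4-ketone, followed by ionic deoxygenation (all-cis, 4α). The lower bond C4(middle)–C8(lower) comes from Friedel–Crafts alkylation by the middle-unit C4 cation (4β).
3. Ring C of the middle unit is built de novo by a one-flask enantioselective boron aldol / intramolecular SNAr annulation of an ortho-fluoroaryl α-silyloxy ketone with 3,4-bis(benzyloxy)benzaldehyde. It forms C2–C3 and O1–C8a.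
4. Enabling feature: in the middle unit C3 lies between the oxygenated C2 and C4. With C4 as a ketone, C3 is an enolate carbon, and the C4 carbonyl on C4a is ortho to C8a of ring A, so a C8a fluoride is displaced by the C2 alkoxide. The cis O1/O3 pair is a syn-aldol pair.
5. Ring order: rings A and B of all units are bought aromatic; ring C of the middle unit is made in the key step; the upper and lower units come intact from (−)-epicatechin.

Key step: step 5

Remark: the enantiomer of the diazaborolidine bromide (used as a pre-formed solution from the commercial bis-sulfonamide and BBr3) is chosen by trial to deliver (2R,3S)-11.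
Remark: the C4 carbinol configurations drawn for the two flavan-4-ols and the tertiary alcohol are the expected major ones; each is erased in the step that follows.

Step 1
Reactants: 1 1,3,5-trifluorobenzene
Product: 2 1,3-bis(benzyloxy)-5-fluorobenzene
Conditions: BnOH (2.1 equiv), NaH, NMP, 0 → 90 °C
Reagents that add atoms: benzyl alcohol, OCc1ccccc1
Why: Two successive SNAr displacements by sodium benzyloxide; the third, on a ring with two alkoxy groups and no other fluorine to activate it, is the slowest, so the stoichiometry should stop the reaction at the monofluoride.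

Step 2
Reactants: 3 methyl glycolate
Product: 4 methyl 2-[(triisopropylsilyl)oxy]acetate
Conditions: TIPSCl, imidazole, DMF, rt
Reagents that add atoms: chlorotri(propan-2-yl)silane (TIPSCl), CC(C)[Si](Cl)(C(C)C)C(C)C
Why: Standard silylation of a primary alcohol; the bulky triisopropylsilyl group is chosen because it resists 1,4-O→O silyl shifts in the later alkoxide chemistry.

Step 3
Reactants: 4 methyl 2-[(triisopropylsilyl)oxy]acetate
Product: 5 N-methoxy-N-methyl-2-[(triisopropylsilyl)oxy]acetamide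
Conditions: MeNH(OMe)·HCl, i-PrMgCl, THF, −20 °C
Reagents that add atoms: N,O-dimethylhydroxylamine hydrochloride, CNOC.Cl
Why: Ester aminolysis by the chloromagnesium amide of N,O-dimethylhydroxylamine, a standard route to N-methoxy-N-methylamides.

Step 4
Reactants: 2 1,3-bis(benzyloxy)-5-fluorobenzene; 5 N-methoxy-N-methyl-2-[(triisopropylsilyl)oxy]acetamide
Product: 7 1-[2,4-bis(benzyloxy)-6-fluorophenyl]-2-[(triisopropylsilyl)oxy]ethan-1-one, via aryllithium 6 (not isolated)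
Conditions: n-BuLi, THF, −78 °C; then 5, −78 °C
Reagents that add atoms: none
Why: Directed ortho-lithiation at the C–H flanked by fluorine and benzyloxy (the most acidic ring position; the two such sites are equivalent), then acylation by the N-methoxy-N-methylamide, whose chelated tetrahedral adduct prevents over-addition; the ortho-fluoroaryllithium is held at −78 °C so that LiF loss to an aryne does not occur.

Step 5
Reactants: 7 1-[2,4-bis(benzyloxy)-6-fluorophenyl]-2-[(triisopropylsilyl)oxy]ethan-1-one; 8 3,4-bis(benzyloxy)benzaldehyde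
Product: 11 (2R,3S)-5,7-bis(benzyloxy)-2-[3,4-bis(benzyloxy)phenyl]-3-[(triisopropylsilyl)oxy]chroman-4-one (2,3-cis), via boron enolate 9 (not isolated), via syn-aldol 10 (not isolated)
Conditions: trans-2-bromo-4,5-diphenyl-1,3-ditosyl-1,3,2-diazaborolidine (enantiomer giving the (2R,3S)-chromanone), i-Pr2NEt, CH2Cl2, −78 → −40 °C; 8, −78 °C; then MeOH, Cs2CO3, DMF, −40 → 0 °C (one flask)
Reagents that add atoms: none
Why: Soft enolisation of 7 by the chiral bromoborane and amine gives Z-boron enolate 9 (aryl ketones enolise to the Z geometry), which adds to 8 through a closed chair transition state; methanolysis of the boron aldolate frees syn-aldol 10, whose caesium alkoxide attacks C8a and expels fluoride through an anionic σ-adduct stabilised by the ortho C4 carbonyl. The closest known reaction types are the reagent-controlled syn-selective boron aldol of ketones and the intramolecular SNAr closure of β-hydroxy ketones carrying an ortho-fluoroaryl group to chroman-4-ones, here run in one flask. Ring C is closed in the 6-exo-trig mode by O1 onto C8a. C2 and C3 are both set in the aldol: the Z-enolate fixes the syn (2,3-cis) relationship and the C2-symmetric sulfonamide ligand on boron fixes the absolute sense (attack on the Si face of 8, giving 2R,3S). The step needs six-ring over five-ring closure and ring closure faster than retro-aldol or C3 epimerisation: O3 carries a silyl group too bulky to shift to O1, the fluoride is ortho to the carbonyl with both benzyloxy groups meta to C8a, and the alkoxide is generated with a weak base at −40 to 0 °C.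

Step 6
Reactants: 11 (2R,3S)-5,7-bis(benzyloxy)-2-[3,4-bis(benzyloxy)phenyl]-3-[(triisopropylsilyl)oxy]chroman-4-one
Product: 12 (2R,3R,4R)-5,7-bis(benzyloxy)-2-[3,4-bis(benzyloxy)phenyl]-3-[(triisopropylsilyl)oxy]chroman-4-ol (all-cis)
Conditions: NaBH4, CeCl3·7H2O, MeOH/THF, −40 → 0 °C
Reagents that add atoms: none
Why: Luche reduction of the aryl ketone; hydride should enter from the β face, opposite the axial 3-silyloxy group, and the nearly neutral medium leaves the base-sensitive C3 centre untouched (the C4 configuration is erased in step 10).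

Step 7
Reactants: 12 (2R,3R,4R)-5,7-bis(benzyloxy)-2-[3,4-bis(benzyloxy)phenyl]-3-[(triisopropylsilyl)oxy]chroman-4-ol
Product: 13 (2R,3R,4R)-5,7-bis(benzyloxy)-2-[3,4-bis(benzyloxy)phenyl]-8-bromo-3-[(triisopropylsilyl)oxy]chroman-4-ol
Conditions: NBS, CH2Cl2, −78 → 0 °C
Reagents that add atoms: N-bromosuccinimide, O=C1CCC(=O)N1Br
Why: Electrophilic aromatic bromination of the phloroglucinol-type ring A, which in 5,7-bis(benzyloxy)flavans goes to C8 (next to the ring oxygen) rather than C6 (between two benzyloxy groups); the bromine blocks self-condensation in step 10 and is the handle for step 14.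

Step 8
Reactants: 14 (−)-epicatechin
Product: 15 5,7,3',4'-tetra-O-benzyl-(−)-epicatechin
Conditions: BnBr, K2CO3, DMF, rt
Reagents that add atoms: benzyl bromide, BrCc1ccccc1
Why: Williamson etherification selective for the four phenols (carbonate does not deprotonate the secondary alcohol); C2 and C3 come from the chiral pool and are not touched.

Step 9
Reactants: 15 5,7,3',4'-tetra-O-benzyl-(−)-epicatechin
Product: 16 5,7,3',4'-tetra-O-benzyl-3-O-(tert-butyldimethylsilyl)-(−)-epicatechin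
Conditions: TBSCl, imidazole, DMF, rt
Reagents that add atoms: tert-butylchlorodimethylsilane (TBSCl), CC(C)(C)[Si](C)(C)Cl
Why: Silylation of the secondary alcohol, so that it can be unmasked together with the middle-unit silyl ether in step 16.

Step 10
Reactants: 13 (2R,3R,4R)-5,7-bis(benzyloxy)-2-[3,4-bis(benzyloxy)phenyl]-8-bromo-3-[(triisopropylsilyl)oxy]chroman-4-ol; 16 5,7,3',4'-tetra-O-benzyl-3-O-(tert-butyldimethylsilyl)-(−)-epicatechin
Product: 17 8-bromo-5,7,3',4'-tetra-O-benzyl-3-O-triisopropylsilyl-epicatechin-(4β→8)-5,7,3',4'-tetra-O-benzyl-3-O-tert-butyldimethylsilyl-epicatechin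
Conditions: 16 (2 equiv), BF3·OEt2, 4 Å MS, CH2Cl2, −78 → −30 °C
Reagents that add atoms: none
Why: Friedel–Crafts alkylation: BF3 ionises the benzylic 4-hydroxyl to a cation stabilised by O1 and the 5,7-benzyloxy groups, C8 of 16 (its most nucleophilic carbon) attacks anti to the axial 3-silyloxy group to set the 3,4-trans (4β) centre, and the C8 bromine of 13 prevents self-condensation.

Step 11
Reactants: 15 5,7,3',4'-tetra-O-benzyl-(−)-epicatechin
Product: 18 3,5,7,3',4'-penta-O-benzyl-(−)-epicatechin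
Conditions: NaH, BnBr, n-Bu4NI (cat.), DMF, 0 °C → rt
Reagents that add atoms: benzyl bromide, BrCc1ccccc1
Why: Williamson etherification of the hindered 3-hydroxyl, giving the upper unit an oxygen mask that is distinct from the silyl ethers and falls in the final hydrogenolysis.

Step 12
Reactants: 18 3,5,7,3',4'-penta-O-benzyl-(−)-epicatechin
Product: 19 (2R,3R,4S)-3,5,7-tris(benzyloxy)-2-[3,4-bis(benzyloxy)phenyl]chroman-4-ol (4β-hydroxy)
Conditions: DDQ, H2O, CH2Cl2, rt
Reagents that add atoms: water, O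
Why: Benzylic oxidation: DDQ abstracts hydride from C4 (activated by the ortho/para oxygen donors of ring A) and water traps the cation trans to the 3-benzyloxy group; the new C4 centre is removed in step 13.

Step 13
Reactants: 19 (2R,3R,4S)-3,5,7-tris(benzyloxy)-2-[3,4-bis(benzyloxy)phenyl]chroman-4-ol
Product: 20 (2R,3S)-3,5,7-tris(benzyloxy)-2-[3,4-bis(benzyloxy)phenyl]chroman-4-one (2,3-cis)
Conditions: DMP, NaHCO3, CH2Cl2, rt
Reagents that add atoms: none
Why: Dess–Martin oxidation of the benzylic alcohol under buffered, non-basic conditions, so the enolisable C3 centre is not epimerised.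

Step 14
Reactants: 17 8-bromo-5,7,3',4'-tetra-O-benzyl-3-O-triisopropylsilyl-epicatechin-(4β→8)-5,7,3',4'-tetra-O-benzyl-3-O-tert-butyldimethylsilyl-epicatechin; 20 (2R,3S)-3,5,7-tris(benzyloxy)-2-[3,4-bis(benzyloxy)phenyl]chroman-4-one
Product: 22 benzyl-protected trimer (upper unit 4α-hydroxy, middle unit 3-O-triisopropylsilyl, lower unit 3-O-tert-butyldimethylsilyl), via aryllithium 21 (not isolated)
Conditions: t-BuLi (2.1 equiv), THF, −78 °C; then 20, −78 °C
Reagents that add atoms: none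
Why: Bromine–lithium exchange (faster than any deprotonation at −78 °C) gives aryllithium 21, which adds 1,2 to ketone 20, the known way to join C8 of one flavan to C4 of a flavan-4-one; attack from the β face is expected and the C4 configuration is erased in step 15.

Step 15
Reactants: 22 benzyl-protected trimer (upper unit 4α-hydroxy, middle unit 3-O-triisopropylsilyl, lower unit 3-O-tert-butyldimethylsilyl)
Product: 23 benzyl-protected trimer (middle unit 3-O-triisopropylsilyl, lower unit 3-O-tert-butyldimethylsilyl)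
Conditions: n-Bu3SnH, TFA, CH2Cl2, 0 °C
Reagents that add atoms: none
Why: Ionic deoxygenation: TFA ionises the doubly benzylic tertiary alcohol and n-Bu3SnH delivers hydride to the cation from the β face, opposite the 2-aryl and 3-benzyloxy groups (both α), so the upper unit should end up 4α (2,3-cis-3,4-cis), as this reduction is known to do in the epicatechin series.

Step 16
Reactants: 23 benzyl-protected trimer (middle unit 3-O-triisopropylsilyl, lower unit 3-O-tert-butyldimethylsilyl)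
Product: 24 benzyl-protected trimer diol (3-hydroxyls of the middle and lower units free)
Conditions: TBAF, THF, rt → 45 °C
Reagents that add atoms: none
Why: Fluoride cleavage of both silyl ethers (the hindered triisopropylsilyl ether needs mild warming); benzyl ethers and both interflavan bonds are inert to TBAF.

Step 17
Reactants: 24 benzyl-protected trimer diol; 25 3,4,5-tris(benzyloxy)benzoic acid
Product: 26 benzyl-protected derivative of the target
Conditions: 25 (4 equiv), DCC, DMAP, CH2Cl2, rt → 40 °C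
Reagents that add atoms: none
Why: Steglich esterification of both secondary alcohols; acylation of the 3-hydroxyls of benzyl-protected 4β→8 dimers with tri-O-benzylgalloyl donors is established, and the upper-unit oxygen stays masked as its benzyl ether.

Step 18
Reactants: 26 benzyl-protected derivative of the target
Product: 27 CNP0279403.2
Conditions: H2 (1 atm), Pd(OH)2/C, THF/MeOH/H2O, rt
Reagents that add atoms: none
Why: Hydrogenolysis of all nineteen benzyl ethers; the aryl esters, the benzylic C–O bonds of the pyran rings and the interflavan C–C bonds should survive, as they do in procyanidin gallates under these conditions.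

**Compound list**

1 | 1,3,5-trifluorobenzene | Fc1cc(F)cc(F)c1 | starting material
2 | 1,3-bis(benzyloxy)-5-fluorobenzene | Fc1cc(OCc2ccccc2)cc(OCc2ccccc2)c1 | intermediate
3 | methyl glycolate | COC(=O)CO | starting material
4 | methyl 2-[(triisopropylsilyl)oxy]acetate | COC(=O)CO[Si](C(C)C)(C(C)C)C(C)C | intermediate
5 | N-methoxy-N-methyl-2-[(triisopropylsilyl)oxy]acetamide | CON(C)C(=O)CO[Si](C(C)C)(C(C)C)C(C)C | intermediate
6 | [2,4-bis(benzyloxy)-6-fluorophenyl]lithium | [Li]c1c(F)cc(OCc2ccccc2)cc1OCc1ccccc1 | intermediate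
7 | 1-[2,4-bis(benzyloxy)-6-fluorophenyl]-2-[(triisopropylsilyl)oxy]ethan-1-one | O=C(CO[Si](C(C)C)(C(C)C)C(C)C)c1c(F)cc(OCc2ccccc2)cc1OCc1ccccc1 | intermediate
8 | 3,4-bis(benzyloxy)benzaldehyde | O=Cc1ccc(OCc2ccccc2)c(OCc2ccccc2)c1 | starting material
9 | Z-boron enolate of 7 on the trans-4,5-diphenyl-1,3-ditosyl-1,3,2-diazaborolidine (ligand stereocentres left unspecified in the SMILES) | Cc1ccc(cc1)S(=O)(=O)N1B(O/C(=C\O[Si](C(C)C)(C(C)C)C(C)C)c2c(F)cc(OCc3ccccc3)cc2OCc2ccccc2)N(C(C1c1ccccc1)c1ccccc1)S(=O)(=O)c1ccc(C)cc1 | intermediate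
10 | (2S,3R)-1-[2,4-bis(benzyloxy)-6-fluorophenyl]-3-[3,4-bis(benzyloxy)phenyl]-3-hydroxy-2-[(triisopropylsilyl)oxy]propan-1-one (syn-aldol) | O=C(c1c(F)cc(OCc2ccccc2)cc1OCc1ccccc1)[C@@H](O[Si](C(C)C)(C(C)C)C(C)C)[C@H](O)c1ccc(OCc2ccccc2)c(OCc2ccccc2)c1 | intermediate
11 | (2R,3S)-5,7-bis(benzyloxy)-2-[3,4-bis(benzyloxy)phenyl]-3-[(triisopropylsilyl)oxy]chroman-4-one (2,3-cis) | CC(C)[Si](C(C)C)(C(C)C)O[C@@H]1C(=O)c2c(OCc3ccccc3)cc(OCc3ccccc3)cc2O[C@@H]1c1ccc(OCc2ccccc2)c(OCc2ccccc2)c1 | intermediate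
12 | (2R,3R,4R)-5,7-bis(benzyloxy)-2-[3,4-bis(benzyloxy)phenyl]-3-[(triisopropylsilyl)oxy]chroman-4-ol (all-cis) | CC(C)[Si](C(C)C)(C(C)C)O[C@@H]1[C@H](O)c2c(OCc3ccccc3)cc(OCc3ccccc3)cc2O[C@@H]1c1ccc(OCc2ccccc2)c(OCc2ccccc2)c1 | intermediate
13 | (2R,3R,4R)-5,7-bis(benzyloxy)-2-[3,4-bis(benzyloxy)phenyl]-8-bromo-3-[(triisopropylsilyl)oxy]chroman-4-ol | CC(C)[Si](C(C)C)(C(C)C)O[C@@H]1[C@H](O)c2c(OCc3ccccc3)cc(OCc3ccccc3)c(Br)c2O[C@@H]1c1ccc(OCc2ccccc2)c(OCc2ccccc2)c1 | intermediate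
14 | (−)-epicatechin, (2R,3R) | O[C@@H]1Cc2c(O)cc(O)cc2O[C@@H]1c1ccc(O)c(O)c1 | starting material
15 | 5,7,3',4'-tetra-O-benzyl-(−)-epicatechin | O[C@@H]1Cc2c(OCc3ccccc3)cc(OCc3ccccc3)cc2O[C@@H]1c1ccc(OCc2ccccc2)c(OCc2ccccc2)c1 | intermediate
16 | 5,7,3',4'-tetra-O-benzyl-3-O-(tert-butyldimethylsilyl)-(−)-epicatechin | CC(C)(C)[Si](C)(C)O[C@@H]1Cc2c(OCc3ccccc3)cc(OCc3ccccc3)cc2O[C@@H]1c1ccc(OCc2ccccc2)c(OCc2ccccc2)c1 | intermediate
17 | 8-bromo-5,7,3',4'-tetra-O-benzyl-3-O-triisopropylsilyl-epicatechin-(4β→8)-5,7,3',4'-tetra-O-benzyl-3-O-tert-butyldimethylsilyl-epicatechin | CC(C)[Si](C(C)C)(C(C)C)O[C@@H]1[C@@H](c2c(OCc6ccccc6)cc(OCc6ccccc6)c3c2O[C@H](c2ccc(OCc6ccccc6)c(OCc6ccccc6)c2)[C@H](O[Si](C)(C)C(C)(C)C)C3)c2c(OCc6ccccc6)cc(OCc6ccccc6)c(Br)c2O[C@@H]1c1ccc(OCc6ccccc6)c(OCc6ccccc6)c1 | intermediate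
18 | 3,5,7,3',4'-penta-O-benzyl-(−)-epicatechin | c1ccccc1CO[C@@H]1Cc2c(OCc3ccccc3)cc(OCc3ccccc3)cc2O[C@@H]1c1ccc(OCc2ccccc2)c(OCc2ccccc2)c1 | intermediate
19 | (2R,3R,4S)-3,5,7-tris(benzyloxy)-2-[3,4-bis(benzyloxy)phenyl]chroman-4-ol | c1ccccc1CO[C@@H]1[C@@H](O)c2c(OCc3ccccc3)cc(OCc3ccccc3)cc2O[C@@H]1c1ccc(OCc2ccccc2)c(OCc2ccccc2)c1 | intermediate
20 | (2R,3S)-3,5,7-tris(benzyloxy)-2-[3,4-bis(benzyloxy)phenyl]chroman-4-one | c1ccccc1CO[C@@H]1C(=O)c2c(OCc3ccccc3)cc(OCc3ccccc3)cc2O[C@@H]1c1ccc(OCc2ccccc2)c(OCc2ccccc2)c1 | intermediate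
21 | C8 aryllithium of the upper unit of 17 (lithium in place of bromine) | CC(C)[Si](C(C)C)(C(C)C)O[C@@H]1[C@@H](c2c(OCc6ccccc6)cc(OCc6ccccc6)c3c2O[C@H](c2ccc(OCc6ccccc6)c(OCc6ccccc6)c2)[C@H](O[Si](C)(C)C(C)(C)C)C3)c2c(OCc6ccccc6)cc(OCc6ccccc6)c([Li])c2O[C@@H]1c1ccc(OCc6ccccc6)c(OCc6ccccc6)c1 | intermediate
22 | benzyl-protected trimer (upper unit 4α-hydroxy, middle unit 3-O-triisopropylsilyl, lower unit 3-O-tert-butyldimethylsilyl) | CC(C)[Si](C(C)C)(C(C)C)O[C@@H]1[C@@H](c2c(OCc6ccccc6)cc(OCc6ccccc6)c3c2O[C@H](c2ccc(OCc6ccccc6)c(OCc6ccccc6)c2)[C@H](O[Si](C)(C)C(C)(C)C)C3)c2c(OCc6ccccc6)cc(OCc6ccccc6)c([C@@]3(O)c4c(OCc6ccccc6)cc(OCc6ccccc6)cc4O[C@H](c4ccc(OCc6ccccc6)c(OCc6ccccc6)c4)[C@@H]3OCc6ccccc6)c2O[C@@H]1c1ccc(OCc6ccccc6)c(OCc6ccccc6)c1 | intermediate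
23 | benzyl-protected trimer (middle unit 3-O-triisopropylsilyl, lower unit 3-O-tert-butyldimethylsilyl) | CC(C)[Si](C(C)C)(C(C)C)O[C@@H]1[C@@H](c2c(OCc6ccccc6)cc(OCc6ccccc6)c3c2O[C@H](c2ccc(OCc6ccccc6)c(OCc6ccccc6)c2)[C@H](O[Si](C)(C)C(C)(C)C)C3)c2c(OCc6ccccc6)cc(OCc6ccccc6)c([C@@H]3c4c(OCc6ccccc6)cc(OCc6ccccc6)cc4O[C@H](c4ccc(OCc6ccccc6)c(OCc6ccccc6)c4)[C@@H]3OCc6ccccc6)c2O[C@@H]1c1ccc(OCc6ccccc6)c(OCc6ccccc6)c1 | intermediate
24 | benzyl-protected trimer diol | O[C@@H]1[C@@H](c2c(OCc6ccccc6)cc(OCc6ccccc6)c3c2O[C@H](c2ccc(OCc6ccccc6)c(OCc6ccccc6)c2)[C@H](O)C3)c2c(OCc6ccccc6)cc(OCc6ccccc6)c([C@@H]3c4c(OCc6ccccc6)cc(OCc6ccccc6)cc4O[C@H](c4ccc(OCc6ccccc6)c(OCc6ccccc6)c4)[C@@H]3OCc6ccccc6)c2O[C@@H]1c1ccc(OCc6ccccc6)c(OCc6ccccc6)c1 | intermediate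
25 | 3,4,5-tris(benzyloxy)benzoic acid | OC(=O)c1cc(OCc2ccccc2)c(OCc2ccccc2)c(OCc2ccccc2)c1 | starting material
26 | benzyl-protected derivative of the target | O=C(c5cc(OCc6ccccc6)c(OCc6ccccc6)c(OCc6ccccc6)c5)O[C@@H]1[C@@H](c2c(OCc6ccccc6)cc(OCc6ccccc6)c3c2O[C@H](c2ccc(OCc6ccccc6)c(OCc6ccccc6)c2)[C@H](OC(=O)c2cc(OCc6ccccc6)c(OCc6ccccc6)c(OCc6ccccc6)c2)C3)c2c(OCc6ccccc6)cc(OCc6ccccc6)c([C@@H]3c4c(OCc6ccccc6)cc(OCc6ccccc6)cc4O[C@H](c4ccc(OCc6ccccc6)c(OCc6ccccc6)c4)[C@@H]3OCc6ccccc6)c2O[C@@H]1c1ccc(OCc6ccccc6)c(OCc6ccccc6)c1 | intermediate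
27 | CNP0279403.2 | O=C(O[C@@H]1[C@@H](c2c(O)cc(O)c3c2O[C@H](c2ccc(O)c(O)c2)[C@H](OC(=O)c2cc(O)c(O)c(O)c2)C3)c2c(O)cc(O)c([C@@H]3c4c(O)cc(O)cc4O[C@H](c4ccc(O)c(O)c4)[C@@H]3O)c2O[C@@H]1c1ccc(O)c(O)c1)c1cc(O)c(O)c(O)c1 | target

**Step count and risks**

Total steps: 18. Longest linear sequence: 12 steps (2, 3, 4, 5, 6, 7, 10, 14, 15, 16, 17, 18, from methyl glycolate).

Steps most likely to fail:

Step 5. Once the alkoxide of 10 is free, retro-aldol cleavage and C3 epimerisation may compete with ring closure and erode the syn relationship and the enantiomeric purity; a slow silyl shift followed by five-ring closure through O3 is a second way to lose material. Fallback, setting out from 7 and 8: the same boron aldol is quenched with pH 7 buffer and syn-aldol 10 is isolated. Evans–Saksena reduction (Me4NBH(OAc)3, AcOH/MeCN, −30 °C) then gives (1R,2S,3R)-1-[2,4-bis(benzyloxy)-6-fluorophenyl]-3-[3,4-bis(benzyloxy)phenyl]-2-[(triisopropylsilyl)oxy]propane-1,3-diol F1, which has no carbonyl and so cannot undergo retro-aldol or epimerise. KH in THF/DMF closes ring C by SNAr of the benzylic alkoxide next to the 3,4-bis(benzyloxy)phenyl ring onto the unactivated fluoroarene, a known pyran closure for catechin-type compounds; the other alkoxide could only form a four-membered ring. The route is rejoined at 12.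

Step 14. The hindered aryllithium 21 may act as a base and enolise ketone 20 (proton transfer instead of carbonyl addition), returning debrominated dimer. Fallback, setting out from 17: bromine–lithium exchange and a methanol quench give the debrominated dimer 5,7,3',4'-tetra-O-benzyl-3-O-triisopropylsilyl-epicatechin-(4β→8)-5,7,3',4'-tetra-O-benzyl-3-O-tert-butyldimethylsilyl-epicatechin F2. Commercial (+)-catechin is benzylated (BnBr, K2CO3, DMF) to 5,7,3',4'-tetra-O-benzyl-(+)-catechin F3 and oxidised with DDQ and 2-ethoxyethanol to (2R,3S,4S)-5,7-bis(benzyloxy)-2-[3,4-bis(benzyloxy)phenyl]-4-(2-ethoxyethoxy)chroman-3-ol F4. TMSOTf-promoted Friedel–Crafts coupling of F4 with C8 of the upper unit of F2 should give, with the 3,4-trans selectivity usual for catechin electrophiles, the protected (4α→8),(4β→8) trimer F5. Dess–Martin oxidation of its only free hydroxyl gives the upper-unit flavan-3-one F6. Reduction with LiBH(s-Bu)3 from the β face, opposite both α-aryl groups, gives the 2,3-cis alcohol F7. NaH/BnBr then rejoins the route at 23.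

Step 7. Bromination may go partly to C6, and traces of HBr may ionise the free benzylic 4-hydroxyl and cause self-condensation. Fallback, setting out from 2: the bromine is placed before ring construction. Ortho-lithiation of 2 (n-BuLi, −78 °C) and a quench with BrCF2CF2Br give 1,5-bis(benzyloxy)-2-bromo-3-fluorobenzene F8. Deprotonation of the remaining C–H between fluorine and benzyloxy with lithium 2,2,6,6-tetramethylpiperidide (no bromine–lithium exchange with an amide base; a halogen dance would be degenerate) and acylation with 5 give 1-[4,6-bis(benzyloxy)-3-bromo-2-fluorophenyl]-2-[(triisopropylsilyl)oxy]ethan-1-one F9. The annulation of step 5 with 8 gives (2R,3S)-5,7-bis(benzyloxy)-2-[3,4-bis(benzyloxy)phenyl]-8-bromo-3-[(triisopropylsilyl)oxy]chroman-4-one F10. Luche reduction as in step 6 rejoins the route at 13.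

Further compounds

F1 | step 5 | (1R,2S,3R)-1-[2,4-bis(benzyloxy)-6-fluorophenyl]-3-[3,4-bis(benzyloxy)phenyl]-2-[(triisopropylsilyl)oxy]propane-1,3-diol | O[C@H](c1c(F)cc(OCc2ccccc2)cc1OCc1ccccc1)[C@@H](O[Si](C(C)C)(C(C)C)C(C)C)[C@H](O)c1ccc(OCc2ccccc2)c(OCc2ccccc2)c1
F2 | step 14 | 5,7,3',4'-tetra-O-benzyl-3-O-triisopropylsilyl-epicatechin-(4β→8)-5,7,3',4'-tetra-O-benzyl-3-O-tert-butyldimethylsilyl-epicatechin | CC(C)[Si](C(C)C)(C(C)C)O[C@@H]1[C@@H](c2c(OCc6ccccc6)cc(OCc6ccccc6)c3c2O[C@H](c2ccc(OCc6ccccc6)c(OCc6ccccc6)c2)[C@H](O[Si](C)(C)C(C)(C)C)C3)c2c(OCc6ccccc6)cc(OCc6ccccc6)cc2O[C@@H]1c1ccc(OCc6ccccc6)c(OCc6ccccc6)c1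
F3 | step 14 | 5,7,3',4'-tetra-O-benzyl-(+)-catechin, (2R,3S) | O[C@H]1Cc2c(OCc3ccccc3)cc(OCc3ccccc3)cc2O[C@@H]1c1ccc(OCc2ccccc2)c(OCc2ccccc2)c1
F4 | step 14 | (2R,3S,4S)-5,7-bis(benzyloxy)-2-[3,4-bis(benzyloxy)phenyl]-4-(2-ethoxyethoxy)chroman-3-ol | O[C@H]1[C@@H](OCCOCC)c2c(OCc3ccccc3)cc(OCc3ccccc3)cc2O[C@@H]1c1ccc(OCc2ccccc2)c(OCc2ccccc2)c1
F5 | step 14 | protected trimer with a 5,7,3',4'-tetra-O-benzyl-catechin upper unit | CC(C)[Si](C(C)C)(C(C)C)O[C@@H]1[C@@H](c2c(OCc6ccccc6)cc(OCc6ccccc6)c3c2O[C@H](c2ccc(OCc6ccccc6)c(OCc6ccccc6)c2)[C@H](O[Si](C)(C)C(C)(C)C)C3)c2c(OCc6ccccc6)cc(OCc6ccccc6)c([C@@H]3c4c(OCc6ccccc6)cc(OCc6ccccc6)cc4O[C@H](c4ccc(OCc6ccccc6)c(OCc6ccccc6)c4)[C@H]3O)c2O[C@@H]1c1ccc(OCc6ccccc6)c(OCc6ccccc6)c1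
F6 | step 14 | upper-unit flavan-3-one of F5 (3-oxo, 2α-aryl, 4α-aryl) | CC(C)[Si](C(C)C)(C(C)C)O[C@@H]1[C@@H](c2c(OCc6ccccc6)cc(OCc6ccccc6)c3c2O[C@H](c2ccc(OCc6ccccc6)c(OCc6ccccc6)c2)[C@H](O[Si](C)(C)C(C)(C)C)C3)c2c(OCc6ccccc6)cc(OCc6ccccc6)c([C@@H]3c4c(OCc6ccccc6)cc(OCc6ccccc6)cc4O[C@H](c4ccc(OCc6ccccc6)c(OCc6ccccc6)c4)C3=O)c2O[C@@H]1c1ccc(OCc6ccccc6)c(OCc6ccccc6)c1
F7 | step 14 | protected trimer with a 5,7,3',4'-tetra-O-benzyl-epicatechin upper unit | CC(C)[Si](C(C)C)(C(C)C)O[C@@H]1[C@@H](c2c(OCc6ccccc6)cc(OCc6ccccc6)c3c2O[C@H](c2ccc(OCc6ccccc6)c(OCc6ccccc6)c2)[C@H](O[Si](C)(C)C(C)(C)C)C3)c2c(OCc6ccccc6)cc(OCc6ccccc6)c([C@@H]3c4c(OCc6ccccc6)cc(OCc6ccccc6)cc4O[C@H](c4ccc(OCc6ccccc6)c(OCc6ccccc6)c4)[C@@H]3O)c2O[C@@H]1c1ccc(OCc6ccccc6)c(OCc6ccccc6)c1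
F8 | step 7 | 1,5-bis(benzyloxy)-2-bromo-3-fluorobenzene | Fc1cc(OCc2ccccc2)cc(OCc2ccccc2)c1Br
F9 | step 7 | 1-[4,6-bis(benzyloxy)-3-bromo-2-fluorophenyl]-2-[(triisopropylsilyl)oxy]ethan-1-one | O=C(CO[Si](C(C)C)(C(C)C)C(C)C)c1c(F)c(Br)c(OCc2ccccc2)cc1OCc1ccccc1
F10 | step 7 | (2R,3S)-5,7-bis(benzyloxy)-2-[3,4-bis(benzyloxy)phenyl]-8-bromo-3-[(triisopropylsilyl)oxy]chroman-4-one | CC(C)[Si](C(C)C)(C(C)C)O[C@@H]1C(=O)c2c(OCc3ccccc3)cc(OCc3ccccc3)c(Br)c2O[C@@H]1c1ccc(OCc2ccccc2)c(OCc2ccccc2)c1
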